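**Strategy**

The route rests on an intramolecular Diels–Alder reaction that forms C5–C10 and C8–C9 and so closes rings A and B in one operation. It exploits the 1,3-relation of the C6 carbonyl and the C8 methylene in ring B: the precursor is an open chain in which a 2-siloxy vinylallene (C5=C6(OSi)–C7=C8=C17) is tied through C4(Me2)–C3HCl–C2HCl–C1 to the E-trisubstituted alkene C9=C10 that already carries C11–C12. The threo C2/C3 dichloride, set beforehand by enantioselective anti-dichlorination of a (Z)-allylic alcohol, is the only stereochemical information in the chain and directs C5, C9 and C10 through a chair tether with both chlorines equatorial. An Evans aldol and imide closure then add C13–C16.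

Key step: step 14

Remark: labdane numbering is used throughout (decalin C1–C10, side chain C11–C12, methylene carbon C17, succinimide C13–C16); TBS = tert-butyldimethylsilyl.
Remark: methyl 2,2-dimethylbut-3-enoate is taken as commercial (otherwise one esterification of the commercial acid).
Remark: O–metal and O–boron forms of a product that are only hydrolysed on work-up are not numbered separately.

**Route**

Step 1
Reactants: 1 methyl 2,2-dimethylbut-3-enoate
Product: 2 2,2-dimethylbut-3-enal
Conditions: DIBAL-H (1.05 equiv), CH2Cl2, −78 °C; Rochelle salt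
Reagents that add atoms: none
Why: Partial DIBAL reduction of an α-quaternary methyl ester should stop at the aldehyde because the tetrahedral aluminate is stable at −78 °C; no stereocentre is formed.

Step 2
Reactants: 2 2,2-dimethylbut-3-enal; 3 methyl 2-[bis(2,2,2-trifluoroethoxy)phosphoryl]acetate
Product: 4 methyl (2Z)-4,4-dimethylhexa-2,5-dienoate
Conditions: KHMDS, 18-crown-6, THF, −78 °C
Reagents that add atoms: none
Why: The Still–Gennari variant of the Horner–Wadsworth–Emmons olefination should give the (Z)-enoate kinetically, and this cis geometry is what later becomes the threo dichloride.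

Step 3
Reactants: 4 methyl (2Z)-4,4-dimethylhexa-2,5-dienoate
Product: 5 (2Z)-4,4-dimethylhexa-2,5-dien-1-ol
Conditions: DIBAL-H (2.2 equiv), CH2Cl2, −78 °C
Reagents that add atoms: none
Why: 1,2-Reduction of the enoate with DIBAL-H should leave both alkenes and the Z geometry untouched.

Step 4
Reactants: 5 (2Z)-4,4-dimethylhexa-2,5-dien-1-ol
Product: 6 (2R,3R)-2,3-dichloro-4,4-dimethylhex-5-en-1-ol
Conditions: t-BuOCl, ClTi(Oi-Pr)3, chiral tridentate Schiff-base ligand (20 mol %, enantiomer selected for the 2R,3R product), hexanes, −20 °C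
Reagents that add atoms: tert-butyl hypochlorite CC(C)(C)OCl; chlorotitanium triisopropoxide CC(C)O[Ti](Cl)(OC(C)C)OC(C)C
Why: Titanium-catalysed enantioselective dichlorination of allylic alcohols: the substrate is bound as its titanium alkoxide, Cl+ and titanium-bound chloride add anti across the Z alkene only, and the ligand selects the face, which should set C2 and C3 as the (2R,3R)-threo dichloride while the unbound vinyl group stays intact.

Step 5
Reactants: 6 (2R,3R)-2,3-dichloro-4,4-dimethylhex-5-en-1-ol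
Product: 7 (2R,3R)-2,3-dichloro-4,4-dimethylhex-5-en-1-yl trifluoromethanesulfonate
Conditions: Tf2O, 2,6-lutidine, CH2Cl2, −78 °C; used at once
Reagents that add atoms: trifluoromethanesulfonic anhydride O=S(=O)(OS(=O)(=O)C(F)(F)F)C(F)(F)F
Why: O-Sulfonylation of the primary alcohol gives the very reactive leaving group needed for substitution at a carbon that the β-chlorine retards; no stereocentre is touched.

Step 6
Reactants: 8 pent-3-yn-1-ol
Product: 9 tert-butyldimethyl(pent-3-yn-1-yloxy)silane
Conditions: TBSCl, imidazole, DMF, 23 °C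
Reagents that add atoms: tert-butyldimethylsilyl chloride CC(C)(C)[Si](C)(C)Cl
Why: Standard silylation of a primary alcohol.

Step 7
Reactants: 9 tert-butyldimethyl(pent-3-yn-1-yloxy)silane
Product: 11 tert-butyl{[(3E)-4-iodopent-3-en-1-yl]oxy}dimethylsilane, via alkenylzirconocene chloride 10 (not isolated)
Conditions: Cp2Zr(H)Cl (2 equiv), THF, 50 °C; then I2, 0 °C
Reagents that add atoms: iodine II
Why: Hydrozirconation with the Schwartz reagent is a syn addition in which zirconium equilibrates to the less hindered methyl-bearing carbon, and iodinolysis with retention should give the (E)-2-iodoalkene with CH3 and the CH2 chain cis.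

Step 8
Reactants: 7 (2R,3R)-2,3-dichloro-4,4-dimethylhex-5-en-1-yl trifluoromethanesulfonate; 11 tert-butyl{[(3E)-4-iodopent-3-en-1-yl]oxy}dimethylsilane
Product: 14 tert-butyl{[(3E,6R,7R)-6,7-dichloro-4,8,8-trimethyldeca-3,9-dien-1-yl]oxy}dimethylsilane, via alkenyllithium 12 (not isolated), via alkenylmagnesium bromide 13 (not isolated)
Conditions: 11, t-BuLi (2.05 equiv), Et2O, −78 °C; MgBr2·OEt2; then 7, Li2CuCl4 (5 mol %), THF, −78 → −20 °C
Reagents that add atoms: none
Why: Iodine–lithium exchange with retention, transmetalation to magnesium and copper-catalysed sp2–sp3 Grignard cross-coupling with the primary triflate should form C1–C10 with the alkene geometry intact, the soft organocopper pathway at low temperature being chosen to outrun E2 loss next to the C2 chloride while the secondary chlorides stay inert.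

Step 9
Reactants: 14 tert-butyl{[(3E,6R,7R)-6,7-dichloro-4,8,8-trimethyldeca-3,9-dien-1-yl]oxy}dimethylsilane
Product: 16 (4R,5R,7E)-10-(TBS-oxy)-4,5-dichloro-3,3,7-trimethyldec-7-en-1-ol, via B-alkyl-9-BBN adduct 15 (not isolated)
Conditions: 9-BBN, THF, 23 °C; then NaOH, H2O2, 0 °C
Reagents that add atoms: hydrogen peroxide OO
Why: Anti-Markovnikov hydroboration with 9-BBN is selective for the monosubstituted vinyl group over the trisubstituted alkene, and oxidation should give the primary C6 alcohol.

Step 10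
Reactants: 16 (4R,5R,7E)-10-(TBS-oxy)-4,5-dichloro-3,3,7-trimethyldec-7-en-1-ol
Product: 17 (4R,5R,7E)-10-(TBS-oxy)-4,5-dichloro-3,3,7-trimethyldec-7-enal
Conditions: Dess–Martin periodinane, NaHCO3, CH2Cl2, 0 → 23 °C
Reagents that add atoms: none
Why: Dess–Martin oxidation under buffered neutral conditions should give the C6 aldehyde without affecting chlorides, alkene or silyl ether.

Step 11
Reactants: 17 (4R,5R,7E)-10-(TBS-oxy)-4,5-dichloro-3,3,7-trimethyldec-7-enal
Product: 18 (7R,8R,10E)-13-(TBS-oxy)-7,8-dichloro-6,6,10-trimethyltridec-10-en-1-yn-4-ol (C4 epimers)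
Conditions: propargyl bromide, In powder, THF/H2O, 23 °C
Reagents that add atoms: propargyl bromide C#CCBr
Why: Indium-mediated Barbier propargylation (SE2′ addition of the allenylindium species) should give the homopropargylic alcohol under conditions that do not reduce alkyl chlorides; the new C6 carbinol centre is oxidised in the next step, so its configuration is irrelevant.

Step 12
Reactants: 18 (7R,8R,10E)-13-(TBS-oxy)-7,8-dichloro-6,6,10-trimethyltridec-10-en-1-yn-4-ol
Product: 20 (7R,8R,10E)-13-(TBS-oxy)-7,8-dichloro-6,6,10-trimethyltrideca-1,2,10-trien-4-one, via propargyl ketone 19 (not isolated)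
Conditions: Dess–Martin periodinane, CH2Cl2, 0 °C; then Et3N (0.2 equiv), 23 °C
Reagents that add atoms: none
Why: Dess–Martin oxidation gives the β,γ-alkynyl ketone, which on brief contact with a tertiary amine should undergo propargyl-to-allenyl prototropy into the conjugated allenyl ketone.

Step 13
Reactants: 20 (7R,8R,10E)-13-(TBS-oxy)-7,8-dichloro-6,6,10-trimethyltrideca-1,2,10-trien-4-one
Product: 21 (4Z,7R,8R,10E)-4,13-bis(TBS-oxy)-7,8-dichloro-6,6,10-trimethyltrideca-1,2,4,10-tetraene
Conditions: TBSOTf, Et3N, Et2O, −78 °C; filtration through basic alumina, used promptly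
Reagents that add atoms: tert-butyldimethylsilyl trifluoromethanesulfonate CC(C)(C)[Si](C)(C)OS(=O)(=O)C(F)(F)F
Why: Soft enolisation (silyl triflate and tertiary amine) can only occur towards C5 and should give the thermodynamically preferred (Z)-silyl enol ether, i.e. the 2-siloxy vinylallene with the bulky C4 tether trans to the allenyl group and so on the outside of the diene.

Step 14
Reactants: 21 (4Z,7R,8R,10E)-4,13-bis(TBS-oxy)-7,8-dichloro-6,6,10-trimethyltrideca-1,2,4,10-tetraene
Product: 22 (2R,3R,5R,9S,10R)-2,3-dichloro-6,12-bis(TBS-oxy)-13,14,15,16-tetranorlabda-6,8(17)-diene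
Conditions: toluene (5 mM), BHT, 80 °C, base-washed sealed glass
Reagents that add atoms: none
Why: Thermal intramolecular [4+2] cycloaddition of a 1,7,9-decatriene whose diene is a 2-siloxy vinylallene, the closest known type being the IMDA of siloxy vinylallenes with unactivated alkenes, which runs at moderate temperature because the sp terminus C8 is unhindered (the quaternary C4 also blocks the [1,5]-H shift that drains other vinylallenes). Ring B is closed by concerted suprafacial formation of C5–C10 and C8–C9, and ring A at the same time by the four-carbon tether that links the bonding termini C5 and C10 (type-1 IMDA, tether in a chair, helped by the gem-dimethyl group). C9 and C10 are related by the E geometry of the dienophile (CH3 and C11 cis, hence 9β chain and 10β CH3), C5 to C10 by the exo position of the tether on the (Z)-enol ether, which leads to the trans ring fusion, and all three to C2/C3 because only the chair with both C–Cl bonds equatorial avoids syn-axial Cl/CH3 contacts with the C4 and C10 methyl groups. The allene keeps its distal π bond as the 8(17)-methylene and the silyl enol ether ends as the C6=C7 dienol ether, i.e. the masked β,γ-enone. The selectivity the step needs is trans over cis ring fusion (exo- over endo-tether transition state); the outside position of C4 on the diene and the boat-like tether demanded by the cis mode are counted on, and this remains the least secure point.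

Step 15
Reactants: 22 (2R,3R,5R,9S,10R)-2,3-dichloro-6,12-bis(TBS-oxy)-13,14,15,16-tetranorlabda-6,8(17)-diene
Product: 23 (2R,3R,5R,9S,10R)-2,3-dichloro-12-hydroxy-13,14,15,16-tetranorlabd-8(17)-en-6-one
Conditions: HF·pyridine, pyridine, THF, 0 → 23 °C
Reagents that add atoms: none
Why: Fluoride-assisted cleavage of both Si–O bonds, with kinetic protonation of the liberated dienol at the α-carbon C7 and not at C17, should release the β,γ-unsaturated ketone with the exocyclic methylene under buffered conditions.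

Step 16
Reactants: 23 (2R,3R,5R,9S,10R)-2,3-dichloro-12-hydroxy-13,14,15,16-tetranorlabd-8(17)-en-6-one
Product: 24 (2R,3R,5R,9S,10R)-2,3-dichloro-6-oxo-13,14,15,16-tetranorlabd-8(17)-en-12-al
Conditions: Dess–Martin periodinane, NaHCO3, CH2Cl2, 0 °C
Reagents that add atoms: none
Why: Buffered Dess–Martin oxidation of the primary alcohol is neutral enough to leave the β,γ-enone unconjugated.

Step 17
Reactants: 25 (4R)-4-benzyl-1,3-oxazolidin-2-one; 26 succinic anhydride
Product: 28 4-[(4R)-4-benzyl-2-oxo-1,3-oxazolidin-3-yl]-4-oxobutanoic acid, via lithium oxazolidinide 27 (not isolated)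
Conditions: n-BuLi, THF, −78 °C; then 26, −78 → 0 °C; aq. HCl
Reagents that add atoms: none
Why: N-Acylation of the lithiated oxazolidinone by ring opening of the cyclic anhydride.

Step 18
Reactants: 28 4-[(4R)-4-benzyl-2-oxo-1,3-oxazolidin-3-yl]-4-oxobutanoic acid
Product: 30 4-[(4R)-4-benzyl-2-oxo-1,3-oxazolidin-3-yl]-4-oxobutanamide, via mixed carbonic anhydride 29 (not isolated)
Conditions: i-BuOCOCl, N-methylmorpholine, THF, −20 °C; then NH3 (0.5 M in 1,4-dioxane)
Reagents that add atoms: ammonia N
Why: Mixed-anhydride activation and ammonolysis give the primary amide, the mixed anhydride being far more electrophilic than the imide carbonyl.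

Step 19
Reactants: 24 (2R,3R,5R,9S,10R)-2,3-dichloro-6-oxo-13,14,15,16-tetranorlabd-8(17)-en-12-al; 30 4-[(4R)-4-benzyl-2-oxo-1,3-oxazolidin-3-yl]-4-oxobutanamide
Product: 32 (2R,3R,5R,9S,10R,12S,13R)-aldol adduct bearing 12-OH and on C13 the (4R)-4-benzyl-2-oxooxazolidine-3-carbonyl group (C16) and CH2C(O)NH2 (C14–C15), via dibutylboron Z-enolate 31 (not isolated)
Conditions: 30 (1.3 equiv), n-Bu2BOTf, i-Pr2NEt, CH2Cl2, −78 → 0 °C; then 24, −78 → −20 °C; pH 7 buffer/MeOH
Reagents that add atoms: none
Why: Evans syn-aldol reaction: the (Z)-boron enolate reacts through a Zimmerman–Traxler chair on the face opposite to the benzyl group of the (R)-auxiliary and should set C13 (R) and C12 (S) together under reagent control, an extra equivalent of boron triflate and base being allowed for the primary amide and none left over to enolise the C6 ketone.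

Step 20
Reactants: 32 (2R,3R,5R,9S,10R,12S,13R)-aldol adduct
Product: 33 Haterumaimide B
Conditions: Et3N, LiCl, DMAP (cat.), THF, 23 °C
Reagents that add atoms: none
Why: Intramolecular N-acylation (5-exo-trig) of the primary amide by the N-acyloxazolidinone should close the succinimide and expel the auxiliary, lactonisation being unable to compete because C15 is an amide, and the mild amine/LiCl conditions are chosen to leave C13 and the β,γ-enone unequilibrated.

**Compound list**

1 | methyl 2,2-dimethylbut-3-enoate | C=CC(C)(C)C(=O)OC | starting material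
2 | 2,2-dimethylbut-3-enal | C=CC(C)(C)C=O | intermediate
3 | methyl 2-[bis(2,2,2-trifluoroethoxy)phosphoryl]acetate | COC(=O)CP(=O)(OCC(F)(F)F)OCC(F)(F)F | starting material
4 | methyl (2Z)-4,4-dimethylhexa-2,5-dienoate | C=CC(C)(C)/C=C\C(=O)OC | intermediate
5 | (2Z)-4,4-dimethylhexa-2,5-dien-1-ol | C=CC(C)(C)/C=C\CO | intermediate
6 | (2R,3R)-2,3-dichloro-4,4-dimethylhex-5-en-1-ol | C=CC(C)(C)[C@@H](Cl)[C@H](Cl)CO | intermediate
7 | (2R,3R)-2,3-dichloro-4,4-dimethylhex-5-en-1-yl trifluoromethanesulfonate | C=CC(C)(C)[C@@H](Cl)[C@H](Cl)COS(=O)(=O)C(F)(F)F | intermediate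
8 | pent-3-yn-1-ol | CC#CCCO | starting material
9 | tert-butyldimethyl(pent-3-yn-1-yloxy)silane | CC#CCCO[Si](C)(C)C(C)(C)C | intermediate
10 | chlorobis(cyclopentadienyl)[(2E)-5-(TBS-oxy)pent-2-en-2-yl]zirconium (not isolated) | C/C(=C\CCO[Si](C)(C)C(C)(C)C)[Zr](Cl)(C1C=CC=C1)C1C=CC=C1 | intermediate
11 | tert-butyl{[(3E)-4-iodopent-3-en-1-yl]oxy}dimethylsilane | C/C(I)=C\CCO[Si](C)(C)C(C)(C)C | intermediate
12 | [(2Z)-5-(TBS-oxy)pent-2-en-2-yl]lithium, CH3 and CH2 cis as in 11 (not isolated) | C/C([Li])=C\CCO[Si](C)(C)C(C)(C)C | intermediate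
13 | bromo[(2E)-5-(TBS-oxy)pent-2-en-2-yl]magnesium (not isolated) | C/C([Mg]Br)=C\CCO[Si](C)(C)C(C)(C)C | intermediate
14 | tert-butyl{[(3E,6R,7R)-6,7-dichloro-4,8,8-trimethyldeca-3,9-dien-1-yl]oxy}dimethylsilane | C=CC(C)(C)[C@@H](Cl)[C@H](Cl)C/C(C)=C/CCO[Si](C)(C)C(C)(C)C | intermediate
15 | 9-[(4R,5R,7E)-10-(TBS-oxy)-4,5-dichloro-3,3,7-trimethyldec-7-en-1-yl]-9-borabicyclo[3.3.1]nonane (not isolated) | C(CC(C)(C)[C@@H](Cl)[C@H](Cl)C/C(C)=C/CCO[Si](C)(C)C(C)(C)C)B1C2CCCC1CCC2 | intermediate
16 | (4R,5R,7E)-10-(TBS-oxy)-4,5-dichloro-3,3,7-trimethyldec-7-en-1-ol | OCCC(C)(C)[C@@H](Cl)[C@H](Cl)C/C(C)=C/CCO[Si](C)(C)C(C)(C)C | intermediate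
17 | (4R,5R,7E)-10-(TBS-oxy)-4,5-dichloro-3,3,7-trimethyldec-7-enal | O=CCC(C)(C)[C@@H](Cl)[C@H](Cl)C/C(C)=C/CCO[Si](C)(C)C(C)(C)C | intermediate
18 | (7R,8R,10E)-13-(TBS-oxy)-7,8-dichloro-6,6,10-trimethyltridec-10-en-1-yn-4-ol (C4 epimers) | C#CCC(O)CC(C)(C)[C@@H](Cl)[C@H](Cl)C/C(C)=C/CCO[Si](C)(C)C(C)(C)C | intermediate
19 | (7R,8R,10E)-13-(TBS-oxy)-7,8-dichloro-6,6,10-trimethyltridec-10-en-1-yn-4-one (not isolated) | C#CCC(=O)CC(C)(C)[C@@H](Cl)[C@H](Cl)C/C(C)=C/CCO[Si](C)(C)C(C)(C)C | intermediate
20 | (7R,8R,10E)-13-(TBS-oxy)-7,8-dichloro-6,6,10-trimethyltrideca-1,2,10-trien-4-one | C=C=CC(=O)CC(C)(C)[C@@H](Cl)[C@H](Cl)C/C(C)=C/CCO[Si](C)(C)C(C)(C)C | intermediate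
21 | (4Z,7R,8R,10E)-4,13-bis(TBS-oxy)-7,8-dichloro-6,6,10-trimethyltrideca-1,2,4,10-tetraene | C=C=C/C(O[Si](C)(C)C(C)(C)C)=C/C(C)(C)[C@@H](Cl)[C@H](Cl)C/C(C)=C/CCO[Si](C)(C)C(C)(C)C | intermediate
22 | (2R,3R,5R,9S,10R)-2,3-dichloro-6,12-bis(TBS-oxy)-13,14,15,16-tetranorlabda-6,8(17)-diene (trans-decalin, 2α,3β-Cl equatorial, 5α-H, 9β-CH2CH2OTBS, 10β-CH3) | C=C1C=C(O[Si](C)(C)C(C)(C)C)[C@H]2C(C)(C)[C@@H](Cl)[C@H](Cl)C[C@]2(C)[C@H]1CCO[Si](C)(C)C(C)(C)C | intermediate
23 | (2R,3R,5R,9S,10R)-2,3-dichloro-12-hydroxy-13,14,15,16-tetranorlabd-8(17)-en-6-one | C=C1CC(=O)[C@H]2C(C)(C)[C@@H](Cl)[C@H](Cl)C[C@]2(C)[C@H]1CCO | intermediate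
24 | (2R,3R,5R,9S,10R)-2,3-dichloro-6-oxo-13,14,15,16-tetranorlabd-8(17)-en-12-al | C=C1CC(=O)[C@H]2C(C)(C)[C@@H](Cl)[C@H](Cl)C[C@]2(C)[C@H]1CC=O | intermediate
25 | (4R)-4-benzyl-1,3-oxazolidin-2-one | O=C1N[C@H](Cc2ccccc2)CO1 | starting material
26 | succinic anhydride | O=C1CCC(=O)O1 | starting material
27 | lithium salt of 25 (not isolated) | [Li]N1[C@H](Cc2ccccc2)COC1=O | intermediate
28 | 4-[(4R)-4-benzyl-2-oxo-1,3-oxazolidin-3-yl]-4-oxobutanoic acid | OC(=O)CCC(=O)N1[C@H](Cc2ccccc2)COC1=O | intermediate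
29 | isobutyl carbonic mixed anhydride of 28 (not isolated) | CC(C)COC(=O)OC(=O)CCC(=O)N1[C@H](Cc2ccccc2)COC1=O | intermediate
30 | 4-[(4R)-4-benzyl-2-oxo-1,3-oxazolidin-3-yl]-4-oxobutanamide | NC(=O)CCC(=O)N1[C@H](Cc2ccccc2)COC1=O | intermediate
31 | dibutylboron (Z)-enolate of 30 (not isolated) | CCCCB(CCCC)O/C(=C\CC(N)=O)N1[C@H](Cc2ccccc2)COC1=O | intermediate
32 | (2R,3R,5R,9S,10R,12S,13R)-aldol adduct: 12-hydroxy, C13 bearing the (4R)-4-benzyl-2-oxooxazolidine-3-carbonyl group and CH2C(O)NH2 | C=C1CC(=O)[C@H]2C(C)(C)[C@@H](Cl)[C@H](Cl)C[C@]2(C)[C@H]1C[C@H](O)[C@H](C(=O)N1[C@H](Cc3ccccc3)COC1=O)CC(N)=O | intermediate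
33 | Haterumaimide B, (2R,3R,5R,9S,10R,12S,13R) | C=C1CC(=O)[C@H]2C(C)(C)[C@@H](Cl)[C@H](Cl)C[C@]2(C)[C@H]1C[C@H](O)[C@H]1CC(=O)NC1=O | target

**Totals and risks**

Total step count: 20. Longest linear sequence: 16 (steps 1–5, 8–16, 19, 20).

Steps most likely to fail:

1. Step 14 (key cycloaddition). The ring fusion may form with low trans/cis selectivity, or the allene may be consumed by oligomerisation before it cyclises. The fallback sets out from aldehyde 17 and replaces the allene by an allylsilane-terminated diene, so that C5 becomes correctable after the cycloaddition. Addition of vinylmagnesium bromide gives the allylic alcohol F1, and Dess–Martin oxidation the vinyl ketone F2. Cross-metathesis with allyltrimethylsilane (Grubbs second-generation catalyst) gives the (E)-γ-silyl enone F3, and soft enolisation (TBSOTf, Et3N) the 2-siloxy diene F4. Its thermal intramolecular Diels–Alder reaction (toluene, 160 °C) gives the cycloadduct F5 as ring-fusion epimers. Saegusa–Ito oxidation with Pd(OAc)2 and then DBU equilibrate C5, now α to a conjugated ketone, to the trans-fused enone F6. TBAF/AcOH removes the silicon from C17, protonates the resulting dienolate kinetically at C7 and cleaves the primary silyl ether, which returns the route to 23.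

2. Step 8 (C1–C10 coupling). E2 loss of triflic acid next to the C2 chloride and halogen–metal side reactions may outrun substitution. The fallback sets out from alcohol 6 and makes the bond through a radical instead of an SN2 process. Appel-type iodination (PPh3, I2, imidazole) gives the primary iodide F7. This is joined to vinyl iodide 11 by nickel-catalysed reductive cross-electrophile coupling (NiBr2·glyme, 4,4′-di-tert-butyl-2,2′-bipyridine, Mn, DMA), in which the C1 radical is captured by nickel faster than it loses the β-chlorine, and the route is rejoined at 14.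

3. Step 4 (enantioselective dichlorination). Opening of the chloronium at the neopentyl carbon C3 may compete poorly with opening at C2, which erodes the enantiomeric excess; the bulky cis substituent may also slow the reaction. The fallback sets out from 5 and obtains the stereochemistry by resolution instead of catalysis. The same titanium-directed dichlorination without the chiral ligand gives the racemic threo dichloro alcohol F8. Esterification with (S)-O-acetylmandelic acid (DCC, DMAP) gives the (2R,3R)-configured mandelate ester F9, which is separated by chromatography from its (2S,3S)-diastereomer F10. DIBAL-H cleavage of F9 returns the route to 6.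

Further compounds
F1 | step 14 | (6R,7R,9E)-12-(TBS-oxy)-6,7-dichloro-5,5,9-trimethyldodeca-1,9-dien-3-ol (C3 epimers) | C=CC(O)CC(C)(C)[C@@H](Cl)[C@H](Cl)C/C(C)=C/CCO[Si](C)(C)C(C)(C)C
F2 | step 14 | (6R,7R,9E)-12-(TBS-oxy)-6,7-dichloro-5,5,9-trimethyldodeca-1,9-dien-3-one | C=CC(=O)CC(C)(C)[C@@H](Cl)[C@H](Cl)C/C(C)=C/CCO[Si](C)(C)C(C)(C)C
F3 | step 14 | (2E,7R,8R,10E)-13-(TBS-oxy)-7,8-dichloro-6,6,10-trimethyl-1-(trimethylsilyl)trideca-2,10-dien-4-one | C[Si](C)(C)C/C=C/C(=O)CC(C)(C)[C@@H](Cl)[C@H](Cl)C/C(C)=C/CCO[Si](C)(C)C(C)(C)C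
F4 | step 14 | (2E,4Z,7R,8R,10E)-4,13-bis(TBS-oxy)-7,8-dichloro-6,6,10-trimethyl-1-(trimethylsilyl)trideca-2,4,10-triene | C[Si](C)(C)C/C=C/C(O[Si](C)(C)C(C)(C)C)=C/C(C)(C)[C@@H](Cl)[C@H](Cl)C/C(C)=C/CCO[Si](C)(C)C(C)(C)C
F5 | step 14 | (2R,3R,9S,10R)-2,3-dichloro-6,12-bis(TBS-oxy)-17-(trimethylsilyl)-13,14,15,16-tetranorlabd-6-ene (C5 epimers, C8 unassigned) | C[Si](C)(C)CC1C=C(O[Si](C)(C)C(C)(C)C)C2C(C)(C)[C@@H](Cl)[C@H](Cl)C[C@]2(C)[C@H]1CCO[Si](C)(C)C(C)(C)C
F6 | step 14 | (2R,3R,5R,9R,10R)-2,3-dichloro-12-(TBS-oxy)-17-(trimethylsilyl)-13,14,15,16-tetranorlabd-7-en-6-one | C[Si](C)(C)CC1=CC(=O)[C@H]2C(C)(C)[C@@H](Cl)[C@H](Cl)C[C@]2(C)[C@H]1CCO[Si](C)(C)C(C)(C)C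
F7 | step 8 | (4R,5S)-4,5-dichloro-6-iodo-3,3-dimethylhex-1-ene | C=CC(C)(C)[C@@H](Cl)[C@H](Cl)CI
F8 | step 4 | rac-(2R*,3R*)-2,3-dichloro-4,4-dimethylhex-5-en-1-ol (both enantiomers) | C=CC(C)(C)[C@@H](Cl)[C@H](Cl)CO.C=CC(C)(C)[C@H](Cl)[C@@H](Cl)CO
F9 | step 4 | (2R,3R)-2,3-dichloro-4,4-dimethylhex-5-en-1-yl (2S)-2-acetoxy-2-phenylacetate | C=CC(C)(C)[C@@H](Cl)[C@H](Cl)COC(=O)[C@@H](OC(C)=O)c1ccccc1
F10 | step 4 | (2S,3S)-2,3-dichloro-4,4-dimethylhex-5-en-1-yl (2S)-2-acetoxy-2-phenylacetate | C=CC(C)(C)[C@H](Cl)[C@@H](Cl)COC(=O)[C@@H](OC(C)=O)c1ccccc1
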